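**Plan**

- Retrosynthesis: after functional-group cuts (C13–OH, the C3 epimer, protecting groups), one operation cuts C4–C5 (ring A), C9–C10 (ring B) and C11–C12 (ring C, the cyclopentene of the bicyclo[3.2.1]octene). What remains is an epoxy enyne chain on a ring D cyclohexenecarboxylate, cut at C8–C16 and C14–C15 (Diels–Alder) and at C6–C7 (alkylation) back to geranyl acetate.
- Enabling feature: the C9=C11 alkene lies between the quaternary C8 and C10 and ends at the bridgehead C12. This is the imprint of a C10 radical adding to an ethynyl group on C8, followed by closure of the vinyl radical onto C12 of an enoate. Ring A (3-OH next to C4 with CH3 and CH2OH) is the imprint of an opened 2,3-epoxy alcohol.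
- Forward order: chain (C1–C7, C18–C20) → 2-alkylacrolein → ring D with C8 → ethynyl group, C16–O and C13 ester → epoxide → rings A, B and C in one flask → C13–OH, inversion at C3, deprotection.
- Stereochemistry: C8 from the catalysed Diels–Alder reaction; C16 from the enone epoxidation; C3 and C4 of the epoxide from Sharpless epoxidation; C4, C5 and C10 from the chair-like cascade steered by C3; C12 from the tether; C13 from equatorial enolate hydroxylation; C3 is inverted at the end through the ketone.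

Key step: step 15

Numbering: C1–C10 are rings A and B; C18 = CH2OH and C19 = CH3 on C4; C20 = CH3 on C10; C11 = vinylic CH; C12 = bridgehead CH; C13 = C(OH)CO2H; C14 and C15 = the CH2CH2 bridge (C15 on C8); C16 = CH(OH) bridge; C17 = CO2H.

Assumption: the sense of induction of the two chiral catalysts (the diol in step 7, the cinchona amine in step 10) is taken as drawn; if a test reaction shows the other sense, the antipodal or pseudoenantiomeric catalyst is used.

**Route**

Step 1
Reactants: 1 geranyl acetate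
Product: 2 (2E,6E)-8-hydroxy-3,7-dimethylocta-2,6-dien-1-yl acetate
Conditions: SeO2 (0.1 equiv), t-BuOOH (70% aq.), salicylic acid (cat.), CH2Cl2, 25 °C
Reagents that add atoms: tert-butyl hydroperoxide (oxygen relayed by SeO2), CC(C)(C)OO
Why: Allylic oxidation with SeO2 (ene reaction, then 2,3-sigmatropic shift) should take the E methyl group of the terminal trisubstituted alkene, the usual site in geranyl esters.

Step 2
Reactants: 2 (2E,6E)-8-hydroxy-3,7-dimethylocta-2,6-dien-1-yl acetate
Product: 3 (2E,6E)-8-(tert-butyldimethylsilyloxy)-3,7-dimethylocta-2,6-dien-1-yl acetate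
Conditions: t-BuMe2SiCl, imidazole, DMF, 0 to 25 °C
Reagents that add atoms: tert-butyldimethylsilyl chloride, CC(C)(C)[Si](C)(C)Cl
Why: Silylation of the primary allylic alcohol keeps the future C18 oxygen apart from the C6 terminus until step 9.

Step 3
Reactants: 3 (2E,6E)-8-(tert-butyldimethylsilyloxy)-3,7-dimethylocta-2,6-dien-1-yl acetate
Product: 4 (2E,6E)-8-(tert-butyldimethylsilyloxy)-3,7-dimethylocta-2,6-dien-1-ol
Conditions: K2CO3, MeOH, 0 °C
Reagents that add atoms: none
Why: Transesterification to methanol should remove the acetate and leave the silyl ether.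

Step 4
Reactants: 4 (2E,6E)-8-(tert-butyldimethylsilyloxy)-3,7-dimethylocta-2,6-dien-1-ol
Product: 5 tert-butyl{[(2E,6E)-8-bromo-2,6-dimethylocta-2,6-dien-1-yl]oxy}dimethylsilane
Conditions: CBr4, PPh3, CH2Cl2, −20 °C
Reagents that add atoms: carbon tetrabromide, BrC(Br)(Br)Br
Why: Appel reaction of a primary allylic alcohol should give the unrearranged E bromide by SN2 displacement of the alkoxyphosphonium ion.

Step 5
Reactants: 5 tert-butyl{[(2E,6E)-8-bromo-2,6-dimethylocta-2,6-dien-1-yl]oxy}dimethylsilane; 6 2-methylprop-2-en-1-ol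
Product: 8 (5E,9E)-11-(tert-butyldimethylsilyloxy)-6,10-dimethyl-2-methylideneundeca-5,9-dien-1-ol, via dilithio methallyl alkoxide 7 (not isolated)
Conditions: 6, n-BuLi (2.1 equiv), TMEDA, Et2O/hexane, 0 to 25 °C; then 5, −78 to 0 °C
Reagents that add atoms: none
Why: Alkylation of the allyl-type dianion of methallyl alcohol, whose two carbon termini are equivalent, with the primary allylic bromide should join C6 to C7 and leave the E C5=C10 alkene untouched.

Step 6
Reactants: 8 (5E,9E)-11-(tert-butyldimethylsilyloxy)-6,10-dimethyl-2-methylideneundeca-5,9-dien-1-ol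
Product: 9 (5E,9E)-11-(tert-butyldimethylsilyloxy)-6,10-dimethyl-2-methylideneundeca-5,9-dienal
Conditions: MnO2 (activated, excess), CH2Cl2, 25 °C
Reagents that add atoms: none
Why: MnO2 should oxidise the allylic alcohol selectively to the 2-alkylacrolein that serves as dienophile.

Step 7
Reactants: 9 (5E,9E)-11-(tert-butyldimethylsilyloxy)-6,10-dimethyl-2-methylideneundeca-5,9-dienal; 10 (E)-3-(tert-butyldimethylsilyloxy)-N,N-dimethylbuta-1,3-dien-1-amine
Product: 11 (1S,2R)-4-(tert-butyldimethylsilyloxy)-2-(dimethylamino)-1-[(3E,7E)-9-(tert-butyldimethylsilyloxy)-4,8-dimethylnona-3,7-dien-1-yl]cyclohex-3-ene-1-carbaldehyde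
Conditions: (4R,5R)-2,2-dimethyl-α,α,α′,α′-tetra(1-naphthyl)-1,3-dioxolane-4,5-dimethanol (TADDOL, 0.2 equiv), toluene, −80 °C; crude 11 is used at once
Reagents that add atoms: none
Why: Diels–Alder reaction of an α-substituted acrolein with a 1-amino-3-siloxydiene under hydrogen-bond catalysis by a chiral diol, a known route to 4,4-disubstituted cyclohexenones, should form C8–C16 and C14–C15 with the amino terminus on the α-carbon, and the diol-bound aldehyde shields one face so that the quaternary C8 is set.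

Step 8
Reactants: 11 (1S,2R)-4-(tert-butyldimethylsilyloxy)-2-(dimethylamino)-1-[(3E,7E)-9-(tert-butyldimethylsilyloxy)-4,8-dimethylnona-3,7-dien-1-yl]cyclohex-3-ene-1-carbaldehyde
Product: 12 (1R,6R)-3-(tert-butyldimethylsilyloxy)-6-ethynyl-N,N-dimethyl-6-[(3E,7E)-9-(tert-butyldimethylsilyloxy)-4,8-dimethylnona-3,7-dien-1-yl]cyclohex-2-en-1-amine
Conditions: Me3SiCHN2, n-BuLi, THF, −78 °C; then 11, −78 to 0 °C
Reagents that add atoms: (trimethylsilyl)diazomethane, C[Si](C)(C)C=[N+]=[N-]
Why: Colvin rearrangement, in which the lithiated diazo compound adds to the non-enolisable aldehyde and Peterson elimination, loss of N2 and a 1,2-hydrogen shift of the alkylidene carbene give the ethynyl group (C9, C11) without touching C8.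

Step 9
Reactants: 12 (1R,6R)-3-(tert-butyldimethylsilyloxy)-6-ethynyl-N,N-dimethyl-6-[(3E,7E)-9-(tert-butyldimethylsilyloxy)-4,8-dimethylnona-3,7-dien-1-yl]cyclohex-2-en-1-amine
Product: 13 (4S)-4-ethynyl-4-[(3E,7E)-9-hydroxy-4,8-dimethylnona-3,7-dien-1-yl]cyclohex-2-en-1-one
Conditions: HF (48% aq.), MeCN, 0 to 25 °C
Reagents that add atoms: none
Why: Acid hydrolysis of the silyl enol ether and β-elimination of dimethylamine should give the enone, and the same reagent cleaves the primary silyl ether so that the C18 hydroxyl is free for step 13.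

Step 10
Reactants: 13 (4S)-4-ethynyl-4-[(3E,7E)-9-hydroxy-4,8-dimethylnona-3,7-dien-1-yl]cyclohex-2-en-1-one
Product: 14 (1S,5R,6S)-5-ethynyl-5-[(3E,7E)-9-hydroxy-4,8-dimethylnona-3,7-dien-1-yl]-7-oxabicyclo[4.1.0]heptan-2-one
Conditions: H2O2 (50% aq.), 9-amino-9-deoxy-epi-quinine bis(trifluoroacetate) (0.1 equiv), dioxane, 35 °C
Reagents that add atoms: hydrogen peroxide, OO
Why: Weitz–Scheffer-type nucleophilic epoxidation through the iminium ion of the enone leaves the isolated alkenes and the alkyne alone, and peroxide should add to C16 anti to the larger alkyl chain on C8 (syn to the slim ethynyl group), a preference the chiral amine is chosen to reinforce.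

Step 11
Reactants: 14 (1S,5R,6S)-5-ethynyl-5-[(3E,7E)-9-hydroxy-4,8-dimethylnona-3,7-dien-1-yl]-7-oxabicyclo[4.1.0]heptan-2-one
Product: 16 (3R,4R)-4-ethynyl-3-hydroxy-4-[(3E,7E)-9-hydroxy-4,8-dimethylnona-3,7-dien-1-yl]cyclohex-1-ene-1-carbaldehyde, via methyl enol ether 15 (not isolated)
Conditions: Ph3P(CH2OMe)Cl (3 equiv), KN(SiMe3)2 (2.9 equiv), THF, 0 °C; then 1 M HCl (aq.), THF, 25 °C
Reagents that add atoms: (methoxymethyl)triphenylphosphonium chloride, COC[P+](c1ccccc1)(c1ccccc1)c1ccccc1.[Cl-]; water, O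
Why: Wittig methoxymethylenation of the ketone places an enol ether next to the epoxide, and mild acid should open the C12–O bond in a vinylogous way and hydrolyse the oxocarbenium ion to the γ-hydroxy enal, so that C16–O keeps its configuration and the alkene lands at C12=C13.

Step 12
Reactants: 16 (3R,4R)-4-ethynyl-3-hydroxy-4-[(3E,7E)-9-hydroxy-4,8-dimethylnona-3,7-dien-1-yl]cyclohex-1-ene-1-carbaldehyde
Product: 18 methyl (3R,4R)-4-ethynyl-3-hydroxy-4-[(3E,7E)-9-hydroxy-4,8-dimethylnona-3,7-dien-1-yl]cyclohex-1-ene-1-carboxylate, via carboxylic acid 17 (not isolated)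
Conditions: NaClO2, NaH2PO4, 2-methyl-2-butene, t-BuOH/H2O, 0 °C; then Me3SiCHN2, MeOH/toluene, 0 °C
Reagents that add atoms: sodium chlorite, [Na+].[O-]Cl=O; (trimethylsilyl)diazomethane, C[Si](C)(C)C=[N+]=[N-]
Why: Pinnick oxidation tolerates the free alcohols, the alkyne and (with the scavenger) the alkenes, and methylation of the acid gives the enoate that serves as the last radical acceptor.

Step 13
Reactants: 18 methyl (3R,4R)-4-ethynyl-3-hydroxy-4-[(3E,7E)-9-hydroxy-4,8-dimethylnona-3,7-dien-1-yl]cyclohex-1-ene-1-carboxylate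
Product: 19 methyl (3R,4R)-4-ethynyl-3-hydroxy-4-{(3E)-6-[(2S,3S)-3-(hydroxymethyl)-3-methyloxiran-2-yl]-4-methylhex-3-en-1-yl}cyclohex-1-ene-1-carboxylate
Conditions: Ti(OiPr)4, L-(+)-diethyl tartrate, t-BuOOH, 4 Å molecular sieves, CH2Cl2, −20 °C
Reagents that add atoms: tert-butyl hydroperoxide, CC(C)(C)OO
Why: Sharpless asymmetric epoxidation of the E 2-methylallylic alcohol should give the (2S,3S)-epoxy alcohol (C3 and C4) under tartrate control, while the electron-poor allylic alcohol of ring D and the isolated C5=C10 alkene should not react.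

Step 14
Reactants: 19 methyl (3R,4R)-4-ethynyl-3-hydroxy-4-{(3E)-6-[(2S,3S)-3-(hydroxymethyl)-3-methyloxiran-2-yl]-4-methylhex-3-en-1-yl}cyclohex-1-ene-1-carboxylate
Product: 20 methyl (3R,4R)-4-ethynyl-3-(triethylsilyloxy)-4-{(3E)-4-methyl-6-[(2S,3S)-3-methyl-3-(triethylsilyloxymethyl)oxiran-2-yl]hex-3-en-1-yl}cyclohex-1-ene-1-carboxylate
Conditions: Et3SiCl, imidazole, DMAP (cat.), DMF, 0 to 25 °C
Reagents that add atoms: chlorotriethylsilane, CC[Si](Cl)(CC)CC
Why: Both hydroxyl groups should be silylated with a silyl chloride and not a triflate, so that the 2,3-epoxy silyl ether does not rearrange.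

Step 15
Reactants: 20 methyl (3R,4R)-4-ethynyl-3-(triethylsilyloxy)-4-{(3E)-4-methyl-6-[(2S,3S)-3-methyl-3-(triethylsilyloxymethyl)oxiran-2-yl]hex-3-en-1-yl}cyclohex-1-ene-1-carboxylate
Product: 25 13-deoxy-3-epi-botryotin F methyl ester 3-O-trimethylsilyl 16,18-bis-O-triethylsilyl ether, via C4 radical 21 (not isolated), via C10 radical 22 (not isolated), via C11 vinyl radical 23 (not isolated), via titanium enolate 24 (not isolated)
Conditions: Cp2TiCl2 (0.3 equiv), Mn dust (8 equiv), Me3SiCl (4 equiv), 2,4,6-collidine (7 equiv), deoxygenated THF (0.01 M), 25 °C; aqueous NaHCO3 work-up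
Reagents that add atoms: chlorotrimethylsilane, C[Si](C)(C)Cl
Why: Proposed new method: Cp2TiCl (trivalent titanium, formed in the flask from Cp2TiCl2 and Mn) should open the epoxide by electron transfer at the tertiary C4, and the β-titanoxy radical 21 should then close ring A by 6-endo-trig addition to C5 (the C4–C5 bond), the tertiary C10 radical 22 ring B by 6-exo-dig addition to the ethynyl carbon C9, and the σ-vinyl radical 23 ring C by 5-exo-trig addition to C12, the β-carbon of the enoate, before a second Cp2TiCl reduces the α-ester radical to the enolate 24 and Me3SiCl silylates both Ti–O bonds and returns Cp2TiCl2. The closest known reaction types are the Cp2TiCl-catalysed radical cyclization of epoxypolyprenes, where every closure is 6-endo-trig onto a trisubstituted alkene, and the 5-exo conjugate cyclization of vinyl radicals formed by radical addition to alkynes; a cascade that runs from an epoxide through an alkyne on a quaternary carbon into an enoate has not been shown. C5 and C10 should follow from a chair-like transition state with the titanoxy group on C3 (fixed by the Sharpless epoxidation) equatorial and from anti addition across the E alkene (trans A/B fusion, axial C20), C4 from the larger CH2OSiEt3 group taking the equatorial place, and C12 from the tether, because C11 can reach C12 only on the ring D face that carries C9; C13 is not controlled here (the kinetic protonation product is drawn) and is set in step 16. The step needs opening at C4 and not C3 (tertiary against secondary radical), endo and not exo first closure (methyl group on C10), attack at C9 and not C11 (exo mode) and at C12 and not C13 (polarity of the enoate and the five-membered ring). It also needs each radical to cyclize before it is reduced: the low stationary concentration of Cp2TiCl in the catalytic protocol and high dilution serve the two tertiary radicals, while the vinyl radical, which must wait for ring B to leave its chair before C11 reaches C12, competes with hydrogen abstraction from THF.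

Step 16
Reactants: 25 13-deoxy-3-epi-botryotin F methyl ester 3-O-trimethylsilyl 16,18-bis-O-triethylsilyl ether
Product: 28 3-epi-botryotin F methyl ester 16,18-bis-O-triethylsilyl ether, via potassium enolate 26 (not isolated), via trimethylsilyl ether 27 (not isolated)
Conditions: KN(SiMe3)2, THF, −78 °C; 2-(phenylsulfonyl)-3-phenyloxaziridine, −78 °C; then K2CO3, MeOH, 0 °C
Reagents that add atoms: 2-(benzenesulfonyl)-3-phenyloxaziridine, O=S(=O)(N1OC1c1ccccc1)c1ccccc1
Why: Enolate hydroxylation with an N-sulfonyloxaziridine should occur on the equatorial face of the exocyclic enolate on chair ring D, away from the one-carbon bridge and the axial hydrogen on C15, which gives the equatorial hydroxyl and axial ester of the target at C13; the methanolysis then frees only the trimethylsilyl ether.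

Step 17
Reactants: 28 3-epi-botryotin F methyl ester 16,18-bis-O-triethylsilyl ether
Product: 29 3-oxo-3-deoxybotryotin F methyl ester 16,18-bis-O-triethylsilyl ether
Conditions: Dess–Martin periodinane, NaHCO3, CH2Cl2, 0 to 25 °C
Reagents that add atoms: none
Why: Dess–Martin oxidation should convert the only secondary alcohol to the ketone, since the tertiary C13 hydroxyl and the silyl ethers are inert.

Step 18
Reactants: 29 3-oxo-3-deoxybotryotin F methyl ester 16,18-bis-O-triethylsilyl ether
Product: 30 botryotin F methyl ester 16,18-bis-O-triethylsilyl ether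
Conditions: LiBH(s-Bu)3 (L-Selectride), THF, −78 °C
Reagents that add atoms: none
Why: A bulky trialkylborohydride should attack the 4,4-disubstituted cyclohexanone from the equatorial direction, away from the axial hydrogens on C1 and C5, and give the axial 3α alcohol, the usual outcome with 4,4-disubstituted 3-oxo terpenoids; the hindered ester should survive at this temperature.

Step 19
Reactants: 30 botryotin F methyl ester 16,18-bis-O-triethylsilyl ether
Product: 32 botryotin F, via lithium carboxylate 31 (not isolated)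
Conditions: LiOH, THF/MeOH/H2O, 40 °C; then 2 M HCl (aq.) to pH 1, 25 °C
Reagents that add atoms: lithium hydroxide, [Li+].[OH-]
Why: Saponification of the α-hydroxy ester followed by acid cleavage of the two triethylsilyl ethers in the same flask should free the acid and the 16- and 18-hydroxyl groups.

**Compound list**

1 | geranyl acetate | CC(=O)OC/C=C(\C)CCC=C(C)C | starting material
2 | (2E,6E)-8-hydroxy-3,7-dimethylocta-2,6-dien-1-yl acetate | CC(=O)OC/C=C(\C)CC/C=C(\C)CO | intermediate
3 | (2E,6E)-8-(tert-butyldimethylsilyloxy)-3,7-dimethylocta-2,6-dien-1-yl acetate | CC(=O)OC/C=C(\C)CC/C=C(\C)CO[Si](C)(C)C(C)(C)C | intermediate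
4 | (2E,6E)-8-(tert-butyldimethylsilyloxy)-3,7-dimethylocta-2,6-dien-1-ol | OC/C=C(\C)CC/C=C(\C)CO[Si](C)(C)C(C)(C)C | intermediate
5 | tert-butyl{[(2E,6E)-8-bromo-2,6-dimethylocta-2,6-dien-1-yl]oxy}dimethylsilane | BrC/C=C(\C)CC/C=C(\C)CO[Si](C)(C)C(C)(C)C | intermediate
6 | 2-methylprop-2-en-1-ol | CC(=C)CO | starting material
7 | dilithio derivative of 2-methylprop-2-en-1-ol (C,O-dianion) | [Li]CC(=C)CO[Li] | intermediate
8 | (5E,9E)-11-(tert-butyldimethylsilyloxy)-6,10-dimethyl-2-methylideneundeca-5,9-dien-1-ol | C=C(CO)CC/C=C(\C)CC/C=C(\C)CO[Si](C)(C)C(C)(C)C | intermediate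
9 | (5E,9E)-11-(tert-butyldimethylsilyloxy)-6,10-dimethyl-2-methylideneundeca-5,9-dienal | C=C(C=O)CC/C=C(\C)CC/C=C(\C)CO[Si](C)(C)C(C)(C)C | intermediate
10 | (E)-3-(tert-butyldimethylsilyloxy)-N,N-dimethylbuta-1,3-dien-1-amine | CN(C)/C=C/C(=C)O[Si](C)(C)C(C)(C)C | starting material
11 | (1S,2R)-4-(tert-butyldimethylsilyloxy)-2-(dimethylamino)-1-[(3E,7E)-9-(tert-butyldimethylsilyloxy)-4,8-dimethylnona-3,7-dien-1-yl]cyclohex-3-ene-1-carbaldehyde (amino group cis to CHO) | O=C[C@@]1(CC/C=C(\C)CC/C=C(\C)CO[Si](C)(C)C(C)(C)C)CCC(O[Si](C)(C)C(C)(C)C)=C[C@H]1N(C)C | intermediate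
12 | (1R,6R)-3-(tert-butyldimethylsilyloxy)-6-ethynyl-N,N-dimethyl-6-[(3E,7E)-9-(tert-butyldimethylsilyloxy)-4,8-dimethylnona-3,7-dien-1-yl]cyclohex-2-en-1-amine | C#C[C@@]1(CC/C=C(\C)CC/C=C(\C)CO[Si](C)(C)C(C)(C)C)CCC(O[Si](C)(C)C(C)(C)C)=C[C@H]1N(C)C | intermediate
13 | (4S)-4-ethynyl-4-[(3E,7E)-9-hydroxy-4,8-dimethylnona-3,7-dien-1-yl]cyclohex-2-en-1-one | C#C[C@@]1(CC/C=C(\C)CC/C=C(\C)CO)CCC(=O)C=C1 | intermediate
14 | (1S,5R,6S)-5-ethynyl-5-[(3E,7E)-9-hydroxy-4,8-dimethylnona-3,7-dien-1-yl]-7-oxabicyclo[4.1.0]heptan-2-one (epoxide cis to ethynyl) | C#C[C@@]1(CC/C=C(\C)CC/C=C(\C)CO)CCC(=O)[C@H]2O[C@@H]12 | intermediate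
15 | methyl enol ether of 14 (C=CH–OMe in place of C=O, E/Z mixture) | C#C[C@@]1(CC/C=C(\C)CC/C=C(\C)CO)CCC(=COC)[C@H]2O[C@@H]12 | intermediate
16 | (3R,4R)-4-ethynyl-3-hydroxy-4-[(3E,7E)-9-hydroxy-4,8-dimethylnona-3,7-dien-1-yl]cyclohex-1-ene-1-carbaldehyde (OH cis to ethynyl) | O=CC1=C[C@@H](O)[C@](C#C)(CC/C=C(\C)CC/C=C(\C)CO)CC1 | intermediate
17 | (3R,4R)-4-ethynyl-3-hydroxy-4-[(3E,7E)-9-hydroxy-4,8-dimethylnona-3,7-dien-1-yl]cyclohex-1-ene-1-carboxylic acid | OC(=O)C1=C[C@@H](O)[C@](C#C)(CC/C=C(\C)CC/C=C(\C)CO)CC1 | intermediate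
18 | methyl (3R,4R)-4-ethynyl-3-hydroxy-4-[(3E,7E)-9-hydroxy-4,8-dimethylnona-3,7-dien-1-yl]cyclohex-1-ene-1-carboxylate | COC(=O)C1=C[C@@H](O)[C@](C#C)(CC/C=C(\C)CC/C=C(\C)CO)CC1 | intermediate
19 | methyl (3R,4R)-4-ethynyl-3-hydroxy-4-{(3E)-6-[(2S,3S)-3-(hydroxymethyl)-3-methyloxiran-2-yl]-4-methylhex-3-en-1-yl}cyclohex-1-ene-1-carboxylate | COC(=O)C1=C[C@@H](O)[C@](C#C)(CC/C=C(\C)CC[C@@H]2O[C@@]2(C)CO)CC1 | intermediate
20 | methyl (3R,4R)-4-ethynyl-3-(triethylsilyloxy)-4-{(3E)-4-methyl-6-[(2S,3S)-3-methyl-3-(triethylsilyloxymethyl)oxiran-2-yl]hex-3-en-1-yl}cyclohex-1-ene-1-carboxylate | COC(=O)C1=C[C@@H](O[Si](CC)(CC)CC)[C@](C#C)(CC/C=C(\C)CC[C@@H]2O[C@@]2(C)CO[Si](CC)(CC)CC)CC1 | intermediate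
21 | tertiary C4 radical from 20 with the C3 oxygen bound to Cp2TiCl | COC(=O)C1=C[C@@H](O[Si](CC)(CC)CC)[C@](C#C)(CC/C=C(\C)CC[C@H](O[Ti](Cl)(C2C=CC=C2)C2C=CC=C2)[C](C)CO[Si](CC)(CC)CC)CC1 | intermediate
22 | ring A closed, tertiary radical at C10 | C[C@@]1(CO[Si](CC)(CC)CC)[C@@H](O[Ti](Cl)(C2C=CC=C2)C2C=CC=C2)CC[C](C)[C@H]1CC[C@]1(C#C)CCC(C(=O)OC)=C[C@H]1O[Si](CC)(CC)CC | intermediate
23 | rings A and B closed, vinyl radical at C11 | C[C@@]1(CO[Si](CC)(CC)CC)[C@@H](O[Ti](Cl)(C2C=CC=C2)C2C=CC=C2)CC[C@]2(C)C(=[CH])[C@@]3(CC[C@@H]12)CCC(C(=O)OC)=C[C@H]3O[Si](CC)(CC)CC | intermediate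
24 | tetracyclic titanium ester enolate at C13 | C[C@@]1(CO[Si](CC)(CC)CC)[C@@H](O[Ti](Cl)(C2C=CC=C2)C2C=CC=C2)CC[C@]2(C)C3=C[C@H]4[C@@H](O[Si](CC)(CC)CC)[C@]3(CC[C@@H]12)CCC4=C(OC)O[Ti](Cl)(C1C=CC=C1)C1C=CC=C1 | intermediate
25 | 13-deoxy-3-epi-botryotin F methyl ester, 3-O-trimethylsilyl, 16,18-bis-O-triethylsilyl ether (3β-silyloxy; H on C13, drawn with the ester axial, C13 epimers expected) | C[C@@]1(CO[Si](CC)(CC)CC)[C@@H](O[Si](C)(C)C)CC[C@]2(C)C3=C[C@H]4[C@@H](O[Si](CC)(CC)CC)[C@]3(CC[C@@H]12)CC[C@@H]4C(=O)OC | intermediate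
26 | potassium ester enolate of 25 | C[C@@]1(CO[Si](CC)(CC)CC)[C@@H](O[Si](C)(C)C)CC[C@]2(C)C3=C[C@H]4[C@@H](O[Si](CC)(CC)CC)[C@]3(CC[C@@H]12)CCC4=C(OC)[O-].[K+] | intermediate
27 | 3-epi-botryotin F methyl ester, 3-O-trimethylsilyl, 16,18-bis-O-triethylsilyl ether | C[C@@]1(CO[Si](CC)(CC)CC)[C@@H](O[Si](C)(C)C)CC[C@]2(C)C3=C[C@H]4[C@@H](O[Si](CC)(CC)CC)[C@]3(CC[C@@H]12)CC[C@]4(O)C(=O)OC | intermediate
28 | 3-epi-botryotin F methyl ester 16,18-bis-O-triethylsilyl ether (3β-OH) | C[C@@]1(CO[Si](CC)(CC)CC)[C@@H](O)CC[C@]2(C)C3=C[C@H]4[C@@H](O[Si](CC)(CC)CC)[C@]3(CC[C@@H]12)CC[C@]4(O)C(=O)OC | intermediate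
29 | 3-oxo-3-deoxybotryotin F methyl ester 16,18-bis-O-triethylsilyl ether | C[C@@]1(CO[Si](CC)(CC)CC)C(=O)CC[C@]2(C)C3=C[C@H]4[C@@H](O[Si](CC)(CC)CC)[C@]3(CC[C@@H]12)CC[C@]4(O)C(=O)OC | intermediate
30 | botryotin F methyl ester 16,18-bis-O-triethylsilyl ether (3α-OH) | C[C@@]1(CO[Si](CC)(CC)CC)[C@H](O)CC[C@]2(C)C3=C[C@H]4[C@@H](O[Si](CC)(CC)CC)[C@]3(CC[C@@H]12)CC[C@]4(O)C(=O)OC | intermediate
31 | lithium carboxylate of botryotin F 16,18-bis-O-triethylsilyl ether | C[C@@]1(CO[Si](CC)(CC)CC)[C@H](O)CC[C@]2(C)C3=C[C@H]4[C@@H](O[Si](CC)(CC)CC)[C@]3(CC[C@@H]12)CC[C@]4(O)C(=O)[O-].[Li+] | intermediate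
32 | botryotin F | C[C@@]1(CO)[C@H](O)CC[C@]2(C)C3=C[C@H]4[C@@H](O)[C@]3(CC[C@@H]12)CC[C@]4(O)C(=O)O | target

**Totals**

Total step count: 19. Longest linear sequence: 19 steps (1 to 32).

**Steps most likely to fail**

Step 15 (Proposed new method).
- What may go wrong: reduction of the C10 radical before it reaches the alkyne; hydrogen abstraction from the solvent by the vinyl radical before ring C closes; loss of control at C4 in the radical closure.
- Fallback: a stepwise polar route of known reaction types that sets out from 20 and comes back at 25.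
- The alkyne of 20 is hydrated in the anti-Markovnikov sense by hydroboration with dicyclohexylborane and oxidation with NaBO3 to the aldehyde F1.
- KN(SiMe3)2 and t-BuMe2SiCl at −78 °C give the silyl enol ether F2.
- MeAlCl2 in CH2Cl2 at −78 °C starts an epoxide-initiated cation–olefin bicyclization (anti opening at C4, chair–chair folding) that the enol silane ends at C9, which should give the tricyclic hydroxy aldehyde F3 with the formyl group equatorial and cis to C16.
- Me3SiCl and imidazole give the trimethylsilyl ether F4.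
- SmI2 (divalent samarium) in THF/MeOH at −78 °C closes C11–C12 by ketyl–olefin cyclization onto the enoate to the tetracyclic C11 alcohol F5.
- Dehydration with methyl N-(triethylammoniosulfonyl)carbamate in toluene can only run toward C9, because C12 is a bridgehead, and gives 25.

Step 10.
- What may go wrong: poor facial selectivity of peroxide addition next to the quaternary C8, which carries through steps 11 and 12 as the C16 epimer of 18.
- Fallback: a correction loop under reagent control that sets out from 18 (as the epimer mixture) and comes back at 18 as one diastereomer.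
- Et3SiCl and imidazole at −40 °C silylate the primary alcohol to the silyl ether F6.
- Dess–Martin periodinane oxidises the ring alcohol to the 3-oxo ester F7, which erases the stereocentre.
- CBS reduction ((S)-2-methyl-CBS-oxazaborolidine, catecholborane, toluene, −78 °C, with the quaternary carbon as the large group) sets C16 to give the alcohol F8.
- Pyridinium p-toluenesulfonate in MeOH removes the silyl group and returns 18.

Step 5.
- What may go wrong: attack of the dianion at the tertiary allylic carbon (SN2′), halogen–lithium exchange and elimination of the bromide.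
- Fallback: a copper-catalysed Grignard coupling that sets out from 5 and comes back at 9.
- 5 is coupled with [2-(1,3-dioxolan-2-yl)ethyl]magnesium bromide under Li2CuCl4 catalysis (THF, −20 °C) to the acetal F9.
- Pyridinium p-toluenesulfonate in wet acetone at 50 °C frees the aldehyde F10.
- α-Methylenation with dimethyl(methylidene)ammonium iodide and Et3N in CH2Cl2 gives 9.

**Further compounds**

F1 | step 15 | aldehyde from 20 (CH2CHO in place of the ethynyl group on C8) | COC(=O)C1=C[C@@H](O[Si](CC)(CC)CC)[C@](CC=O)(CC/C=C(\C)CC[C@@H]2O[C@@]2(C)CO[Si](CC)(CC)CC)CC1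
F2 | step 15 | tert-butyldimethylsilyl enol ether of F1 (E/Z mixture) | COC(=O)C1=C[C@@H](O[Si](CC)(CC)CC)[C@](C=CO[Si](C)(C)C(C)(C)C)(CC/C=C(\C)CC[C@@H]2O[C@@]2(C)CO[Si](CC)(CC)CC)CC1
F3 | step 15 | tricyclic 3β-hydroxy 9-carbaldehyde (rings A and B closed, 9α-H, ring D spiro at C8) | C[C@@]1(CO[Si](CC)(CC)CC)[C@@H](O)CC[C@]2(C)[C@@H](C=O)[C@@]3(CC[C@@H]12)CCC(C(=O)OC)=C[C@H]3O[Si](CC)(CC)CC
F4 | step 15 | 3-O-trimethylsilyl ether of F3 | C[C@@]1(CO[Si](CC)(CC)CC)[C@@H](O[Si](C)(C)C)CC[C@]2(C)[C@@H](C=O)[C@@]3(CC[C@@H]12)CCC(C(=O)OC)=C[C@H]3O[Si](CC)(CC)CC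
F5 | step 15 | tetracyclic C11 alcohol (9α-H, C11 epimers; 25 with water added across C9=C11) | C[C@@]1(CO[Si](CC)(CC)CC)[C@@H](O[Si](C)(C)C)CC[C@]2(C)[C@H]3C(O)[C@H]4[C@@H](O[Si](CC)(CC)CC)[C@]3(CC[C@@H]12)CC[C@@H]4C(=O)OC
F6 | step 10 | primary triethylsilyl ether of 18 (mixture of ring-carbinol epimers) | COC(=O)C1=CC(O)[C@](C#C)(CC/C=C(\C)CC/C=C(\C)CO[Si](CC)(CC)CC)CC1
F7 | step 10 | methyl (4R)-4-ethynyl-3-oxo-4-[(3E,7E)-4,8-dimethyl-9-(triethylsilyloxy)nona-3,7-dien-1-yl]cyclohex-1-ene-1-carboxylate | COC(=O)C1=CC(=O)[C@](C#C)(CC/C=C(\C)CC/C=C(\C)CO[Si](CC)(CC)CC)CC1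
F8 | step 10 | methyl (3R,4R)-4-ethynyl-3-hydroxy-4-[(3E,7E)-4,8-dimethyl-9-(triethylsilyloxy)nona-3,7-dien-1-yl]cyclohex-1-ene-1-carboxylate | COC(=O)C1=C[C@@H](O)[C@](C#C)(CC/C=C(\C)CC/C=C(\C)CO[Si](CC)(CC)CC)CC1
F9 | step 5 | 2-[(4E,8E)-10-(tert-butyldimethylsilyloxy)-5,9-dimethyldeca-4,8-dien-1-yl]-1,3-dioxolane | C1COC(O1)CCC/C=C(\C)CC/C=C(\C)CO[Si](C)(C)C(C)(C)C
F10 | step 5 | (5E,9E)-11-(tert-butyldimethylsilyloxy)-6,10-dimethylundeca-5,9-dienal | O=CCCC/C=C(\C)CC/C=C(\C)CO[Si](C)(C)C(C)(C)C
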